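## Retrosynthetic overview

1. The two halves of the target are mirror-image xanthanolide units. The target is the exo Diels–Alder adduct (bonds C3–C11′ and C5–C13′) of 8-epi-xanthatin (diene, upper half) with the 1,5-epoxide of ent-8-epi-xanthatin (dienophile, lower half), hydroxylated at C1.
2. One racemic synthesis of 8-epi-xanthatin therefore serves both halves; it is divided at the end by an enantiomer-selective epoxidation that gives diene and dienophile in one step.
3. Cycloheptene ring: one-carbon ring expansion (1,2-alkyl shift) of a cis-fused methylene-lactone cyclohexanone with TMSCHN2, giving a regiodefined enol sulfonate for a Heck coupling with methyl vinyl ketone.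
4. Lactone ring: intramolecular Rauhut–Currier cyclisation of a cis-4-acryloyloxy-6-methylcyclohexenone, made from 4-hydroxycyclohexenone by methylation and Mitsunobu inversion.
5. Ring order: cyclohexenone (bought) → γ-lactone → cycloheptene (ring expansion) → epoxide (lower half) → spiro-cyclohexene (union), then the C1 hydroxyl.

Assumption: xanthanolide numbering is used (C7/C8 lactone-fused carbons, C10 methyl-bearing, C1=C5 ring alkene, C2–C4 side chain, C11–C13 methylene lactone; primes = lower epoxide half); compounds with the prefix rac are written as the enantiomer of the upper-half series, and racemic 1 is taken as commercially available.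

## Route

Step 1
Reactants: 1 rac-4-hydroxycyclohex-2-en-1-one; 2 iodomethane
Product: 3 rac-(4S,6S)-4-hydroxy-6-methylcyclohex-2-en-1-one (trans)
Conditions: LiN(iPr)2 (2.2 equiv), THF–DMPU, −78 °C; MeI (1.05 equiv), −78 → −40 °C; AcOH quench
Reagents that add atoms: iodomethane, CI
Why: Kinetic alkoxide–enolate dianion alkylation: the cross-conjugated lithium enolate is C-methylated at C6 by axial attack on the face away from the C4 oxygen substituent, which sets the trans C4/C6 relationship (minor cis isomer removed by chromatography).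

Step 2
Reactants: 3 rac-(4S,6S)-4-hydroxy-6-methylcyclohex-2-en-1-one; 4 prop-2-enoic acid
Product: 5 rac-(1R,5S)-5-methyl-4-oxocyclohex-2-en-1-yl prop-2-enoate (cis)
Conditions: PPh3, DIAD, THF, BHT (cat.), 0 → 23 °C
Reagents that add atoms: prop-2-enoic acid, C=CC(=O)O
Why: Mitsunobu esterification displaces the oxyphosphonium by SN2 with inversion at the carbinol carbon, turning the trans alcohol into the cis acrylate in which the future C8 oxygen and the C10 methyl are on the same face.

Step 3
Reactants: 5 rac-(1R,5S)-5-methyl-4-oxocyclohex-2-en-1-yl prop-2-enoate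
Product: 6 rac-(3aR,6S,7aR)-6-methyl-3-methylidene-3a,4,7,7a-tetrahydro-1-benzofuran-2,5(3H,6H)-dione (cis-fused)
Conditions: PBu3 (0.2 equiv), t-AmOH, 23 °C
Reagents that add atoms: none
Why: Intramolecular Rauhut–Currier reaction: PBu3 adds to the acrylate, the phosphonium enolate closes 5-exo-trig onto the enone β-carbon and PBu3 is expelled, so the new C7 stereocentre is forced cis to the C8 oxygen by the fused five-membered ring and the α-methylene lactone is formed directly.

Step 4
Reactants: 6 rac-(3aR,6S,7aR)-6-methyl-3-methylidene-3a,4,7,7a-tetrahydro-1-benzofuran-2,5(3H,6H)-dione; 7 (trimethylsilyl)diazomethane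
Product: 10 rac-(3aR,7S,8aR)-7-methyl-3-methylidene-2-oxo-3,3a,4,7,8,8a-hexahydro-2H-cyclohepta[b]furan-6-yl nonafluorobutane-1-sulfonate, via rac-α-silyl cycloheptanone 8 (not isolated), via rac-silyl enol ether 9 (not isolated)
Conditions: Sc(OTf)3 (10 mol %), TMSCHN2 (1.2 equiv), PhMe, −78 → 40 °C; then THF, C4F9SO2F (1.5 equiv), Bu4NF (0.3 equiv), 0 → 23 °C
Reagents that add atoms: (trimethylsilyl)diazomethane, C[Si](C)(C)C=[N+]=[N-]; nonafluorobutane-1-sulfonyl fluoride, O=S(=O)(F)C(F)(F)C(F)(F)C(F)(F)C(F)(F)F
Why: Lewis-acid-catalysed diazoalkane–carbonyl homologation (Tiffeneau–Demjanov-type 1,2-shift) in which the less substituted α-CH2 (C6) migrates with loss of N2 rather than the methyl-bearing C10, followed by 1,3-Brook silyl shift to the Δ1(5) enol silane and fluoride-catalysed O-sulfonylation, which fixes the alkene position without a strong base and touches no stereocentre.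

Step 5
Reactants: 10 rac-(3aR,7S,8aR)-7-methyl-3-methylidene-2-oxo-3,3a,4,7,8,8a-hexahydro-2H-cyclohepta[b]furan-6-yl nonafluorobutane-1-sulfonate; 11 but-3-en-2-one
Product: 12 rac-8-epi-xanthatin, rac-(3aR,7S,8aR)-7-methyl-3-methylidene-6-[(1E)-3-oxobut-1-en-1-yl]-3,3a,4,7,8,8a-hexahydro-2H-cyclohepta[b]furan-2-one
Conditions: Pd(OAc)2 (5 mol %), PPh3 (10 mol %), Et3N (2 equiv), but-3-en-2-one (5 equiv), DMF, 60 °C
Reagents that add atoms: but-3-en-2-one, CC(=O)C=C
Why: Heck reaction of the alkenyl nonaflate with excess methyl vinyl ketone gives the (E)-dienone by syn insertion and syn β-hydride elimination, the 1,1-disubstituted lactone methylene being a much poorer acceptor than the monosubstituted enone.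

Step 6
Reactants: 12 rac-8-epi-xanthatin
Product: 13 8-epi-xanthatin, the (3aR,7S,8aR) enantiomer (recovered unreacted) and 14 (1R,5R,7S,8S,10R)-1,5-epoxy-ent-8-epi-xanthatin (C1–C5 epoxide of the (3aS,7R,8aS) enantiomer, oxygen anti to the C10 methyl)
Conditions: D-fructose-derived Shi ketone (0.3 equiv), KHSO5 (0.6 equiv), K2CO3, Bu4NHSO4 (cat.), MeCN–CH2(OMe)2–aq. Na2B4O7/Na2EDTA (pH 10.5), −10 °C, stopped at ca. 52% conversion
Reagents that add atoms: potassium peroxymonosulfate, [K+].[O-]S(=O)(=O)OO
Why: Proposed new method: kinetic resolution of a racemic cross-conjugated cycloheptadienone by chiral dioxirane epoxidation — the electrophilic dioxirane attacks only the electron-richest C1=C5 alkene and its spiro transition state delivers oxygen to the face that gives the (1R,5R) epoxide, which is the face anti to the allylic C10 methyl in the (3aS,7R,8aS) enantiomer (matched, fast) but the methyl-shielded face in the (3aR,7S,8aR) enantiomer (mismatched, slow), so one enantiomer is epoxidised with both epoxide stereocentres set and the other is recovered; closest known reaction: Shi epoxidation used for kinetic resolution of racemic 1,6-disubstituted cyclohexenes.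

Step 7
Reactants: 13 8-epi-xanthatin, (3aR,7S,8aR); 14 (1R,5R,7S,8S,10R)-1,5-epoxy-ent-8-epi-xanthatin
Product: 15 Diels–Alder adduct, the target without the C1 hydroxyl and with the ring alkene at C1=C2 and a hydrogen at C3 (3S,5S,7R,8R,10S upper half; 1′R,5′R,7′S,8′S,10′R,11′R lower half)
Conditions: PhMe (2 M), BHT (5 mol %), degassed, 100 °C, sealed tube, 48 h (14 2 equiv, excess recovered)
Reagents that add atoms: none
Why: Thermal Diels–Alder reaction in which the excess of 14 (a dienophile only, its ring alkene being epoxidised) outruns self-dimerisation of 13; ortho/para orientation joins the acetyl-bearing C3 to the lactone α-carbon C11′ and C5 to C13′, the s-cis-locked methylene lactone reacts exo with respect to its carbonyl on its convex face (the H7′ side) and the diene is attacked on the face away from the C7–C9 body of its chair cycloheptene, which sets C5 (S) and the spiro carbon C11′ (R) and leaves a C3 stereocentre that is erased in step 8.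

Step 8
Reactants: 15 Diels–Alder adduct
Product: 17 CNP0177598.2 (target), via C1-hydroperoxide 16 (not isolated)
Conditions: O2 (1 atm), DBU (0.2 equiv), MeCN, 0 °C; then PPh3 (1.1 equiv), 0 °C
Reagents that add atoms: dioxygen, O=O
Why: Base-mediated autoxidation of a β,γ-unsaturated ketone (γ-hydroperoxidation of the extended dienolate, then phosphine reduction): DBU removes the doubly activated C3–H, O2 adds at C1 by axial attack anti to the pseudoaxial C5–H so that the new C–O bond is trans to H5 (1S, trans-fused rings), the double bond moves into conjugation at C2=C3 and PPh3 reduces the tertiary hydroperoxide.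

## Compound list

1 | rac-4-hydroxycyclohex-2-en-1-one | OC1CCC(=O)C=C1 | starting material
2 | iodomethane | CI | starting material
3 | rac-(4S,6S)-4-hydroxy-6-methylcyclohex-2-en-1-one (trans) | O[C@H]1C[C@H](C)C(=O)C=C1 | intermediate
4 | prop-2-enoic acid (acrylic acid) | C=CC(=O)O | starting material
5 | rac-(1R,5S)-5-methyl-4-oxocyclohex-2-en-1-yl prop-2-enoate (cis) | C=CC(=O)O[C@@H]1C[C@H](C)C(=O)C=C1 | intermediate
6 | rac-(3aR,6S,7aR)-6-methyl-3-methylidene-3a,4,7,7a-tetrahydro-1-benzofuran-2,5(3H,6H)-dione | C=C1C(=O)O[C@@H]2C[C@H](C)C(=O)C[C@H]12 | intermediate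
7 | (trimethylsilyl)diazomethane | C[Si](C)(C)C=[N+]=[N-] | starting material
8 | rac-(3aR,7S,8aR)-7-methyl-3-methylidene-5-(trimethylsilyl)hexahydro-2H-cyclohepta[b]furan-2,6(3H)-dione (C5 epimers) | C=C1C(=O)O[C@@H]2C[C@H](C)C(=O)C([Si](C)(C)C)C[C@H]12 | intermediate
9 | rac-(3aR,7S,8aR)-7-methyl-3-methylidene-6-[(trimethylsilyl)oxy]-3,3a,4,7,8,8a-hexahydro-2H-cyclohepta[b]furan-2-one | C=C1C(=O)O[C@@H]2C[C@H](C)C(O[Si](C)(C)C)=CC[C@H]12 | intermediate
10 | rac-(3aR,7S,8aR)-7-methyl-3-methylidene-2-oxo-3,3a,4,7,8,8a-hexahydro-2H-cyclohepta[b]furan-6-yl nonafluorobutane-1-sulfonate | C=C1C(=O)O[C@@H]2C[C@H](C)C(OS(=O)(=O)C(F)(F)C(F)(F)C(F)(F)C(F)(F)F)=CC[C@H]12 | intermediate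
11 | but-3-en-2-one (methyl vinyl ketone) | CC(=O)C=C | starting material
12 | rac-8-epi-xanthatin, rac-(3aR,7S,8aR)-7-methyl-3-methylidene-6-[(1E)-3-oxobut-1-en-1-yl]-3,3a,4,7,8,8a-hexahydro-2H-cyclohepta[b]furan-2-one | C=C1C(=O)O[C@@H]2C[C@H](C)C(/C=C/C(C)=O)=CC[C@H]12 | intermediate
13 | 8-epi-xanthatin, (3aR,7S,8aR) enantiomer | C=C1C(=O)O[C@@H]2C[C@H](C)C(/C=C/C(C)=O)=CC[C@H]12 | intermediate
14 | (1R,5R,7S,8S,10R)-1,5-epoxy-ent-8-epi-xanthatin (epoxide oxygen anti to the C10 methyl) | C=C1C(=O)O[C@H]2C[C@@H](C)[C@]3(/C=C/C(C)=O)O[C@@H]3C[C@@H]12 | intermediate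
15 | Diels–Alder adduct: 1-deoxy target with C1=C2 alkene and 3S C3–H (5S,7R,8R,10S; 1′R,5′R,7′S,8′S,10′R,11′R) | C=C1C(=O)O[C@@H]2C[C@H](C)C3=C[C@H](C(C)=O)[C@]4(C[C@@H]3C[C@H]12)C(=O)O[C@H]1C[C@@H](C)[C@]2(/C=C/C(C)=O)O[C@@H]2C[C@H]14 | intermediate
16 | C1-hydroperoxide of the target (OOH in place of OH, 1S) | C=C1C(=O)O[C@@H]2C[C@H](C)[C@@]3(OO)C=C(C(C)=O)[C@]4(C[C@@H]3C[C@H]12)C(=O)O[C@H]1C[C@@H](C)[C@]2(/C=C/C(C)=O)O[C@@H]2C[C@H]14 | intermediate
17 | CNP0177598.2 (1S,5S,7R,8R,10S upper half; 1′R,5′R,7′S,8′S,10′R,11′R lower half) | C=C1C(=O)O[C@@H]2C[C@H](C)[C@@]3(O)C=C(C(C)=O)[C@]4(C[C@@H]3C[C@H]12)C(=O)O[C@H]1C[C@@H](C)[C@]2(/C=C/C(C)=O)O[C@@H]2C[C@H]14 | target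

## Step count and risks

Total step count: 8. Longest linear sequence: 8 steps (1 → 17; both halves come from the same sequence, which divides at step 6 and rejoins at step 7).

Steps most likely to fail:

Step 4 (ring expansion, silyl shift and sulfonylation in one pot). The silyl shift may be incomplete, or the fluoride-generated enolate may be lost to the lactone methylene. The fallback sets out from 6 and separates the tasks. BF3·OEt2/TMSCHN2 in CH2Cl2 at −78 °C with acidic work-up (the α-silyl ketone 8 is protodesilylated) gives rac-(3aR,7S,8aR)-7-methyl-3-methylidenehexahydro-2H-cyclohepta[b]furan-2,6(3H)-dione F1. Kinetic deprotonation on the CH2 side with KN(SiMe3)2 in THF at −78 °C and trapping with PhNTf2 gives rac-(3aR,7S,8aR)-7-methyl-3-methylidene-2-oxo-3,3a,4,7,8,8a-hexahydro-2H-cyclohepta[b]furan-6-yl trifluoromethanesulfonate F2. F2 undergoes the Heck reaction under the step 5 conditions and comes back to the route at 12. Regiocontrol then rests on kinetic enolisation of an isolated ketone, not on the Brook shift.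

Step 6 (proposed new step). The selectivity factor may be too low, or the basic aqueous medium may damage the methylene lactone. The fallback sets out from 12 and uses known chemistry. Preparative chromatography on a chiral stationary phase (amylose tris(3,5-dimethylphenylcarbamate), supercritical CO2/MeOH) separates 13 from its mirror image ent-8-epi-xanthatin F3. Substrate-controlled epoxidation of F3 with dimethyldioxirane in acetone at 0 °C, anti to the C10 methyl, gives 14. The route is rejoined at 13 and 14.

Step 7 (Diels–Alder union). Self-dimerisation of 13 may compete, and the diene-face or exo selectivity is not secured by precedent. The fallback sets out from 13 and masks its dienophile. PhSH with catalytic Et3N in CH2Cl2 at −20 °C adds to the lactone methylene to give 13-(phenylsulfanyl)-11,13-dihydro-8-epi-xanthatin F4, which can act only as a diene. Cycloaddition of F4 with 14 at 12 kbar and 23 °C in CH2Cl2 gives the 13-(phenylsulfanyl)-11,13-dihydro derivative of the adduct F5. Oxidation with mCPBA (1.0 equiv, −78 °C) gives the sulfoxide F6. Thermal syn-elimination in PhMe at 110 °C restores the methylene lactone and comes back to the route at 15.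

Further compounds

F1 | step 4 | rac-(3aR,7S,8aR)-7-methyl-3-methylidenehexahydro-2H-cyclohepta[b]furan-2,6(3H)-dione | C=C1C(=O)O[C@@H]2C[C@H](C)C(=O)CC[C@H]12
F2 | step 4 | rac-(3aR,7S,8aR)-7-methyl-3-methylidene-2-oxo-3,3a,4,7,8,8a-hexahydro-2H-cyclohepta[b]furan-6-yl trifluoromethanesulfonate | C=C1C(=O)O[C@@H]2C[C@H](C)C(OS(=O)(=O)C(F)(F)F)=CC[C@H]12
F3 | step 6 | ent-8-epi-xanthatin, (3aS,7R,8aS) enantiomer | C=C1C(=O)O[C@H]2C[C@@H](C)C(/C=C/C(C)=O)=CC[C@@H]12
F4 | step 7 | 13-(phenylsulfanyl)-11,13-dihydro-8-epi-xanthatin (C11 epimers) | c1ccccc1SCC1C(=O)O[C@@H]2C[C@H](C)C(/C=C/C(C)=O)=CC[C@H]12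
F5 | step 7 | 13-(phenylsulfanyl)-11,13-dihydro derivative of adduct 15 (C11 epimers) | c1ccccc1SCC1C(=O)O[C@@H]2C[C@H](C)C3=C[C@H](C(C)=O)[C@]4(C[C@@H]3C[C@H]12)C(=O)O[C@H]1C[C@@H](C)[C@]2(/C=C/C(C)=O)O[C@@H]2C[C@H]14
F6 | step 7 | S-oxide of F5 (sulfoxide, epimers at sulfur and C11) | O=S(CC1C(=O)O[C@@H]2C[C@H](C)C3=C[C@H](C(C)=O)[C@]4(C[C@@H]3C[C@H]12)C(=O)O[C@H]1C[C@@H](C)[C@]2(/C=C/C(C)=O)O[C@@H]2C[C@H]14)c1ccccc1
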